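**Plan** (chromene numbering: O1, C2, C3, C4, C4a, C5–C8, C8a; ring A = dihydropyranone, ring B = carbocycle)
1. Retrosynthetic cuts, in order: C6–prenyl; C8–CH(Ph) together with an O7–acyl lactone bond; O1–C2 and C3–C4 of ring A; the CH2–CH bond of the C11 side chain next to C6.
2. Forward: 2,4,6-trihydroxybenzaldehyde is masked (O1 silyl ether, O5/O7 MOM ethers) and converted to a benzylic bromide, which alkylates a chiral imide; a Wittig reaction completes the C11 chain; O1 alone is freed and the ring is formylated ortho to it (future C4).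
3. Ring A is built next. C2 and C3, two adjacent methyl-bearing carbons between O1 and the C4 carbonyl, are the carbons of symmetrical but-2-yne. Rhodium hydroacylation joins C3 to C4; quinine-catalysed 6-endo attack of O1 on C2 closes the ring. O1 is the only unprotected phenol oxygen ortho to C4a.
4. Then MOM removal, carbene-catalysed annulation at C8 (lactone on O7, opened to the acid) and, last, dearomatising C-prenylation of ring B at C6.
5. Stereochemistry: side-chain CH from the (R)-oxazolidinone; C2/C3 (cis) from alkaloid-controlled O1 addition and kinetic protonation; benzylic CH from the chiral carbene; C6 from the chiral palladium ligand.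

Key step: step 12

Assumption: the β-triketone formed in step 15 is taken to rest as the tautomer drawn for the target (C4 enol hydrogen-bonded to the C5 ketone), so no separate tautomerisation is planned.

**Step 1**
Reactants: 1 2,4,6-trihydroxybenzaldehyde
Product: 2 2,6-dihydroxy-4-{[tri(propan-2-yl)silyl]oxy}benzaldehyde
Conditions: i-Pr3SiCl (1.05 equiv), imidazole, DMF, 0 °C
Reagents that add atoms: chlorotri(propan-2-yl)silane, CC(C)[Si](Cl)(C(C)C)C(C)C
Why: The 4-hydroxyl is the most acidic and the only one neither chelated to nor flanked by the formyl group, so one equivalent of the bulky silyl chloride should silylate it selectively (site-selective O-silylation).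

**Step 2**
Reactants: 2 2,6-dihydroxy-4-{[tri(propan-2-yl)silyl]oxy}benzaldehyde
Product: 3 2,6-bis(methoxymethoxy)-4-{[tri(propan-2-yl)silyl]oxy}benzaldehyde
Conditions: MOMCl (3 equiv), K2CO3, acetone, reflux
Reagents that add atoms: chloromethyl methyl ether, COCCl
Why: Carbonate-mediated O-alkylation with the reactive chloromethyl ether acetalises both chelated ortho-phenols, and the aryl silyl ether is stable to K2CO3 in acetone.

**Step 3**
Reactants: 3 2,6-bis(methoxymethoxy)-4-{[tri(propan-2-yl)silyl]oxy}benzaldehyde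
Product: 4 [2,6-bis(methoxymethoxy)-4-{[tri(propan-2-yl)silyl]oxy}phenyl]methanol
Conditions: NaBH4, EtOH/THF, 0 °C
Reagents that add atoms: none
Why: Borohydride reduces the aryl aldehyde to the benzylic alcohol while acetals and the silyl ether are inert.

**Step 4**
Reactants: 4 [2,6-bis(methoxymethoxy)-4-{[tri(propan-2-yl)silyl]oxy}phenyl]methanol
Product: 5 [4-(bromomethyl)-3,5-bis(methoxymethoxy)phenoxy]tri(propan-2-yl)silane
Conditions: CBr4, PPh3, CH2Cl2, −20 °C; filtered through a short pad and used at once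
Reagents that add atoms: tetrabromomethane, BrC(Br)(Br)Br
Why: The Appel reaction replaces the benzylic hydroxyl by bromide under neutral conditions that spare the acid-labile MOM ethers; the electron-rich bromide is labile and is therefore used at once.

**Step 5**
Reactants: 6 5-methylhex-5-enoic acid; 7 (4R)-4-benzyl-1,3-oxazolidin-2-one
Product: 9 (4R)-4-benzyl-3-(5-methylhex-5-enoyl)-1,3-oxazolidin-2-one, via mixed pivalic anhydride 8 (not isolated)
Conditions: t-BuCOCl, Et3N, THF, −20 °C; then 7, LiCl, rt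
Reagents that add atoms: none
Why: Acylation of the oxazolidinone through the mixed pivalic anhydride with LiCl/Et3N is the standard mild way to load the auxiliary.

**Step 6**
Reactants: 9 (4R)-4-benzyl-3-(5-methylhex-5-enoyl)-1,3-oxazolidin-2-one; 5 [4-(bromomethyl)-3,5-bis(methoxymethoxy)phenoxy]tri(propan-2-yl)silane
Product: 11 (4R)-4-benzyl-3-[(2S)-2-{[2,6-bis(methoxymethoxy)-4-{[tri(propan-2-yl)silyl]oxy}phenyl]methyl}-5-methylhex-5-enoyl]-1,3-oxazolidin-2-one, via sodium Z-enolate 10 (not isolated)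
Conditions: NaN(SiMe3)2, THF, −78 °C; then 5, −78 → −40 °C
Reagents that add atoms: none
Why: Evans alkylation, in which the chelated Z-enolate is attacked by the reactive benzylic bromide on the face opposite the benzyl group of the (R)-auxiliary, which sets the side-chain stereocentre as S.

**Step 7**
Reactants: 11 (4R)-4-benzyl-3-[(2S)-2-{[2,6-bis(methoxymethoxy)-4-{[tri(propan-2-yl)silyl]oxy}phenyl]methyl}-5-methylhex-5-enoyl]-1,3-oxazolidin-2-one
Product: 12 (2S)-2-{[2,6-bis(methoxymethoxy)-4-{[tri(propan-2-yl)silyl]oxy}phenyl]methyl}-5-methylhex-5-en-1-ol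
Conditions: LiBH4, MeOH (1 equiv), Et2O, 0 °C
Reagents that add atoms: none
Why: LiBH4 cleaves the imide reductively to the primary alcohol without touching the α-stereocentre, the silyl ether or the acetals, and releases the auxiliary for recovery.

**Step 8**
Reactants: 12 (2S)-2-{[2,6-bis(methoxymethoxy)-4-{[tri(propan-2-yl)silyl]oxy}phenyl]methyl}-5-methylhex-5-en-1-ol
Product: 13 (2S)-2-{[2,6-bis(methoxymethoxy)-4-{[tri(propan-2-yl)silyl]oxy}phenyl]methyl}-5-methylhex-5-enal
Conditions: 1,1,1-triacetoxy-1,1-dihydro-1,2-benziodoxol-3(1H)-one (DMP), CH2Cl2, 0 °C → rt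
Reagents that add atoms: none
Why: Dess–Martin oxidation stops at the aldehyde and is mild enough not to epimerise the α-branched centre.

**Step 9**
Reactants: 13 (2S)-2-{[2,6-bis(methoxymethoxy)-4-{[tri(propan-2-yl)silyl]oxy}phenyl]methyl}-5-methylhex-5-enal; 14 propan-2-yl(triphenyl)phosphonium iodide
Product: 15 {3,5-bis(methoxymethoxy)-4-[(2S)-5-methyl-2-(2-methylprop-1-en-1-yl)hex-5-en-1-yl]phenoxy}tri(propan-2-yl)silane
Conditions: 14, n-BuLi, THF, 0 °C; then 13, −78 → 0 °C
Reagents that add atoms: propan-2-yl(triphenyl)phosphonium iodide (14), CC(C)[P+](c1ccccc1)(c1ccccc1)c1ccccc1.[I-]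
Why: Wittig reaction of the non-stabilised isopropylidene ylide with the aldehyde at low temperature gives the trisubstituted alkene (no E/Z issue) and is fast enough to outrun α-epimerisation.

**Step 10**
Reactants: 15 {3,5-bis(methoxymethoxy)-4-[(2S)-5-methyl-2-(2-methylprop-1-en-1-yl)hex-5-en-1-yl]phenoxy}tri(propan-2-yl)silane
Product: 16 3,5-bis(methoxymethoxy)-4-[(2S)-5-methyl-2-(2-methylprop-1-en-1-yl)hex-5-en-1-yl]phenol
Conditions: Bu4NF, THF, 0 °C; aq. NH4Cl
Reagents that add atoms: none
Why: Fluoride cleaves only the Si–O bond, so O1 becomes the single free phenol while O5 and O7 stay as MOM ethers.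

**Step 11**
Reactants: 16 3,5-bis(methoxymethoxy)-4-[(2S)-5-methyl-2-(2-methylprop-1-en-1-yl)hex-5-en-1-yl]phenol
Product: 17 6-hydroxy-2,4-bis(methoxymethoxy)-3-[(2S)-5-methyl-2-(2-methylprop-1-en-1-yl)hex-5-en-1-yl]benzaldehyde
Conditions: MgCl2, Et3N, (CH2O)n, MeCN, 80 °C
Reagents that add atoms: paraformaldehyde (as formaldehyde), C=O
Why: Magnesium-mediated ortho-formylation (Mg phenoxide, formaldehyde, then hydride transfer to a second formaldehyde) is specific for the position next to a free phenol, and the two positions ortho to O1 are equivalent, so the formyl carbon (future C4) can enter only at the future C4a.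

**Step 12**
Reactants: 17 6-hydroxy-2,4-bis(methoxymethoxy)-3-[(2S)-5-methyl-2-(2-methylprop-1-en-1-yl)hex-5-en-1-yl]benzaldehyde; 18 but-2-yne
Product: 20 (2R,3S)-5,7-bis(methoxymethoxy)-2,3-dimethyl-6-[(2S)-5-methyl-2-(2-methylprop-1-en-1-yl)hex-5-en-1-yl]-2,3-dihydro-4H-chromen-4-one, via tigloyl phenol 19 (not isolated)
Conditions: [Rh(OH)(cod)]2 (cod = cycloocta-1,5-diene, 2.5 mol %), Fe(C5H4PPh2)2 (dppf, 6 mol %), but-2-yne (5 equiv), toluene, 80 °C, sealed tube; excess alkyne removed, then quinine (20 mol %), PhCl, 15 °C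
Reagents that add atoms: but-2-yne (18), CC#CC
Why: Monovalent rhodium, held by the O1 phenoxide, inserts into the formyl C–H of 17, the acyl–Rh–H adds syn across symmetrical but-2-yne and reductive elimination gives the (E)-enone 19, so C3–C4 is made with no regiochemical question; the closest known reaction types are the rhodium-catalysed hydroacylation of internal alkynes by salicylaldehydes and the cinchona-alkaloid-catalysed intramolecular oxa-Michael addition of o-tigloylphenols. Ring A then closes in the 6-endo-trig mode by attack of O1 on C2 inside the quinine–substrate complex (quinuclidine nitrogen to O1–H, C9 hydroxyl to the C4 carbonyl). C2 (R) is fixed by the alkaloid, which is expected to deliver O1 to the Re face of the β-carbon (quinidine, its pseudo-enantiomer, would be used if the sense proved opposite). C3 (S) follows from kinetic protonation of the resulting enol on the face anti to the new C2 methyl group, which gives the cis-2,3-dimethyl ring. The step needs oxygen selectivity and kinetic cis control: O5 and O7 are MOM ethers, so O1 is the only oxygen that can reach C2, and the low temperature and weak base keep C3 from equilibrating to the trans isomer.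

**Step 13**
Reactants: 20 (2R,3S)-5,7-bis(methoxymethoxy)-2,3-dimethyl-6-[(2S)-5-methyl-2-(2-methylprop-1-en-1-yl)hex-5-en-1-yl]-2,3-dihydro-4H-chromen-4-one
Product: 21 (2R,3S)-5,7-dihydroxy-2,3-dimethyl-6-[(2S)-5-methyl-2-(2-methylprop-1-en-1-yl)hex-5-en-1-yl]-2,3-dihydro-4H-chromen-4-one
Conditions: HCl (1.25 M in MeOH), 35 °C
Reagents that add atoms: none
Why: Acid-catalysed acetal exchange with methanol removes both MOM groups under conditions that leave isolated alkenes untouched and are too mild and short to enolise C3.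

**Step 14**
Reactants: 21 (2R,3S)-5,7-dihydroxy-2,3-dimethyl-6-[(2S)-5-methyl-2-(2-methylprop-1-en-1-yl)hex-5-en-1-yl]-2,3-dihydro-4H-chromen-4-one; 22 3-phenylprop-2-ynal
Product: 24 (3S)-3-{(2R,3S)-5,7-dihydroxy-2,3-dimethyl-6-[(2S)-5-methyl-2-(2-methylprop-1-en-1-yl)hex-5-en-1-yl]-4-oxo-3,4-dihydro-2H-chromen-8-yl}-3-phenylpropanoic acid, via lactone 23 (not isolated)
Conditions: (5aS,10bR)-2-mesityl-5a,10b-dihydro-4H,6H-indeno[2,1-b][1,2,4]triazolo[4,3-d][1,4]oxazin-2-ium chloride (10 mol %), toluene, 40 °C; then LiOH, THF/H2O, 0 °C; 1 M HCl to pH 3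
Reagents that add atoms: 3-phenylprop-2-ynal (22), O=CC#Cc1ccccc1; lithium hydroxide (aqueous), [Li+].[OH-]
Why: Carbene redox catalysis turns the ynal into an α,β-unsaturated acyl azolium that is attacked by C8, the only unsubstituted nucleophilic carbon of the 5,7-dihydroxychromanone enol system, and is then acylated onto O7 (formal [3+3] annulation of a stable enol), the chiral aminoindanol-derived carbene shielding one face of the acceptor so that the benzylic centre is expected to form as S under catalyst control (the mirror-image salt would be used if the sense proved opposite), after which hydroxide opens the aryl lactone to the acid.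

**Step 15**
Reactants: 24 (3S)-3-{(2R,3S)-5,7-dihydroxy-2,3-dimethyl-6-[(2S)-5-methyl-2-(2-methylprop-1-en-1-yl)hex-5-en-1-yl]-4-oxo-3,4-dihydro-2H-chromen-8-yl}-3-phenylpropanoic acid; 25 3-methylbut-2-en-1-yl acetate
Product: 26 (3S)-3-{(2R,3S,6S)-4-hydroxy-2,3-dimethyl-6-[(2S)-5-methyl-2-(2-methylprop-1-en-1-yl)hex-5-en-1-yl]-6-(3-methylbut-2-en-1-yl)-5,7-dioxo-3,5,6,7-tetrahydro-2H-chromen-8-yl}-3-phenylpropanoic acid (target)
Conditions: Pd2(dba)3·CHCl3 (dba = dibenzylideneacetone, 2.5 mol %), enantiopure trans-N,N'-bis[2-(diphenylphosphino)benzoyl]cyclohexane-1,2-diamine (7.5 mol %), Et3N (3 equiv), THF, 0 °C → rt; aq. citric acid work-up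
Reagents that add atoms: 3-methylbut-2-en-1-yl acetate (25), CC(C)=CCOC(C)=O
Why: Proposed new method: oxidative addition of zerovalent palladium to prenyl acetate gives a cationic π-prenyl complex that is attacked at its CH2 terminus by C6, the carbon flanked by the two phenoxide oxygens O5 and O7 (C-alkylation is irreversible, whereas O-prenylation of phenoxide or carboxylate is reversed by palladium), and the chiral diphosphine pocket is expected to distinguish the two faces of the planar nucleophile, whose flanks differ (C5 next to the pyranone carbonyl, C7 next to the benzylic arm), so that C6 is set as S under catalyst control (the ligand enantiomer that leads to 26 would be chosen by a test reaction); the closest known reaction types are the palladium-catalysed asymmetric allylic dearomatisation of phenols and naphthols and the racemic base- or palladium-mediated C-prenylation of acylphloroglucinols.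

**Compound list**
1 | 2,4,6-trihydroxybenzaldehyde | O=Cc1c(O)cc(O)cc1O | starting material
2 | 2,6-dihydroxy-4-{[tri(propan-2-yl)silyl]oxy}benzaldehyde | O=Cc1c(O)cc(O[Si](C(C)C)(C(C)C)C(C)C)cc1O | intermediate
3 | 2,6-bis(methoxymethoxy)-4-{[tri(propan-2-yl)silyl]oxy}benzaldehyde | O=Cc1c(OCOC)cc(O[Si](C(C)C)(C(C)C)C(C)C)cc1OCOC | intermediate
4 | [2,6-bis(methoxymethoxy)-4-{[tri(propan-2-yl)silyl]oxy}phenyl]methanol | OCc1c(OCOC)cc(O[Si](C(C)C)(C(C)C)C(C)C)cc1OCOC | intermediate
5 | [4-(bromomethyl)-3,5-bis(methoxymethoxy)phenoxy]tri(propan-2-yl)silane | BrCc1c(OCOC)cc(O[Si](C(C)C)(C(C)C)C(C)C)cc1OCOC | intermediate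
6 | 5-methylhex-5-enoic acid | C=C(C)CCCC(=O)O | starting material
7 | (4R)-4-benzyl-1,3-oxazolidin-2-one | O=C1N[C@H](Cc2ccccc2)CO1 | starting material
8 | 2,2-dimethylpropanoic 5-methylhex-5-enoic anhydride | C=C(C)CCCC(=O)OC(=O)C(C)(C)C | intermediate
9 | (4R)-4-benzyl-3-(5-methylhex-5-enoyl)-1,3-oxazolidin-2-one | C=C(C)CCCC(=O)N1[C@H](Cc2ccccc2)COC1=O | intermediate
10 | sodium (1Z)-1-[(4R)-4-benzyl-2-oxo-1,3-oxazolidin-3-yl]-5-methylhexa-1,5-dien-1-olate | C=C(C)CC/C=C(\[O-])N1[C@H](Cc2ccccc2)COC1=O.[Na+] | intermediate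
11 | (4R)-4-benzyl-3-[(2S)-2-{[2,6-bis(methoxymethoxy)-4-{[tri(propan-2-yl)silyl]oxy}phenyl]methyl}-5-methylhex-5-enoyl]-1,3-oxazolidin-2-one | C=C(C)CC[C@H](C(=O)N1[C@H](Cc2ccccc2)COC1=O)Cc1c(OCOC)cc(O[Si](C(C)C)(C(C)C)C(C)C)cc1OCOC | intermediate
12 | (2S)-2-{[2,6-bis(methoxymethoxy)-4-{[tri(propan-2-yl)silyl]oxy}phenyl]methyl}-5-methylhex-5-en-1-ol | C=C(C)CC[C@H](CO)Cc1c(OCOC)cc(O[Si](C(C)C)(C(C)C)C(C)C)cc1OCOC | intermediate
13 | (2S)-2-{[2,6-bis(methoxymethoxy)-4-{[tri(propan-2-yl)silyl]oxy}phenyl]methyl}-5-methylhex-5-enal | C=C(C)CC[C@H](C=O)Cc1c(OCOC)cc(O[Si](C(C)C)(C(C)C)C(C)C)cc1OCOC | intermediate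
14 | propan-2-yl(triphenyl)phosphonium iodide | CC(C)[P+](c1ccccc1)(c1ccccc1)c1ccccc1.[I-] | starting material
15 | {3,5-bis(methoxymethoxy)-4-[(2S)-5-methyl-2-(2-methylprop-1-en-1-yl)hex-5-en-1-yl]phenoxy}tri(propan-2-yl)silane | C=C(C)CC[C@H](C=C(C)C)Cc1c(OCOC)cc(O[Si](C(C)C)(C(C)C)C(C)C)cc1OCOC | intermediate
16 | 3,5-bis(methoxymethoxy)-4-[(2S)-5-methyl-2-(2-methylprop-1-en-1-yl)hex-5-en-1-yl]phenol | C=C(C)CC[C@H](C=C(C)C)Cc1c(OCOC)cc(O)cc1OCOC | intermediate
17 | 6-hydroxy-2,4-bis(methoxymethoxy)-3-[(2S)-5-methyl-2-(2-methylprop-1-en-1-yl)hex-5-en-1-yl]benzaldehyde | C=C(C)CC[C@H](C=C(C)C)Cc1c(OCOC)cc(O)c(C=O)c1OCOC | intermediate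
18 | but-2-yne | CC#CC | starting material
19 | (2E)-1-{6-hydroxy-2,4-bis(methoxymethoxy)-3-[(2S)-5-methyl-2-(2-methylprop-1-en-1-yl)hex-5-en-1-yl]phenyl}-2-methylbut-2-en-1-one | C=C(C)CC[C@H](C=C(C)C)Cc1c(OCOC)cc(O)c(C(=O)/C(C)=C/C)c1OCOC | intermediate
20 | (2R,3S)-5,7-bis(methoxymethoxy)-2,3-dimethyl-6-[(2S)-5-methyl-2-(2-methylprop-1-en-1-yl)hex-5-en-1-yl]-2,3-dihydro-4H-chromen-4-one | C=C(C)CC[C@H](C=C(C)C)Cc1c(OCOC)cc2O[C@H](C)[C@H](C)C(=O)c2c1OCOC | intermediate
21 | (2R,3S)-5,7-dihydroxy-2,3-dimethyl-6-[(2S)-5-methyl-2-(2-methylprop-1-en-1-yl)hex-5-en-1-yl]-2,3-dihydro-4H-chromen-4-one | C=C(C)CC[C@H](C=C(C)C)Cc1c(O)cc2O[C@H](C)[C@H](C)C(=O)c2c1O | intermediate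
22 | 3-phenylprop-2-ynal | O=CC#Cc1ccccc1 | starting material
23 | (2R,3S,10S)-5-hydroxy-2,3-dimethyl-6-[(2S)-5-methyl-2-(2-methylprop-1-en-1-yl)hex-5-en-1-yl]-10-phenyl-2,3,9,10-tetrahydro-4H,8H-pyrano[2,3-f]chromene-4,8-dione | C=C(C)CC[C@H](C=C(C)C)Cc1c(O)c2C(=O)[C@@H](C)[C@@H](C)Oc2c2[C@H](c3ccccc3)CC(=O)Oc12 | intermediate
24 | (3S)-3-{(2R,3S)-5,7-dihydroxy-2,3-dimethyl-6-[(2S)-5-methyl-2-(2-methylprop-1-en-1-yl)hex-5-en-1-yl]-4-oxo-3,4-dihydro-2H-chromen-8-yl}-3-phenylpropanoic acid | C=C(C)CC[C@H](C=C(C)C)Cc1c(O)c2C(=O)[C@@H](C)[C@@H](C)Oc2c([C@@H](CC(=O)O)c2ccccc2)c1O | intermediate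
25 | 3-methylbut-2-en-1-yl acetate | CC(C)=CCOC(C)=O | starting material
26 | (3S)-3-{(2R,3S,6S)-4-hydroxy-2,3-dimethyl-6-[(2S)-5-methyl-2-(2-methylprop-1-en-1-yl)hex-5-en-1-yl]-6-(3-methylbut-2-en-1-yl)-5,7-dioxo-3,5,6,7-tetrahydro-2H-chromen-8-yl}-3-phenylpropanoic acid | C=C(C)CC[C@H](C=C(C)C)C[C@@]1(CC=C(C)C)C(=O)C2=C(O)[C@@H](C)[C@@H](C)OC2=C([C@@H](CC(=O)O)c2ccccc2)C1=O | target

**Step count**
Total: 15 steps. Longest linear sequence: 14 steps (steps 1–4 and 6–15, from 2,4,6-trihydroxybenzaldehyde); step 5 is a one-step branch.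

**Steps most likely to fail**

Step 15 (bears the label). The chiral palladium complex may fail to distinguish the two faces of C6, because both flanks are oxygenated and the existing stereocentres are remote. The π-prenyl unit may also be captured at oxygen, at C8, or through its tertiary terminus. Fallback with known chemistry: acid 24 is C-prenylated in the classical way for acylphloroglucinols (3-methylbut-2-enyl bromide, aqueous KOH, 0 °C), without stereocontrol at C6. This should give 26 together with its C6 epimer, (3S)-3-{(2R,3S,6R)-4-hydroxy-2,3-dimethyl-6-[(2S)-5-methyl-2-(2-methylprop-1-en-1-yl)hex-5-en-1-yl]-6-(3-methylbut-2-en-1-yl)-5,7-dioxo-3,5,6,7-tetrahydro-2H-chromen-8-yl}-3-phenylpropanoic acid F1. Since the other four stereocentres are fixed, the two are diastereomers and would be separated by preparative reversed-phase HPLC; the route is rejoined at 26.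

Step 12 (key step). On the doubly ortho-substituted aldehyde the acyl–rhodium hydride may lose CO faster than it inserts the alkyne. Rhodium phenoxide left in the flask may also close 19 without stereocontrol before quinine takes over, eroding both enantio- and cis-selectivity. Fallback: from 17, carbonyl addition of the vinyllithium made from (E)-2-bromobut-2-ene and t-BuLi (retention of alkene geometry; THF, −78 °C) should give the allylic alcohol 2-[(2E)-1-hydroxy-2-methylbut-2-en-1-yl]-3,5-bis(methoxymethoxy)-4-[(2S)-5-methyl-2-(2-methylprop-1-en-1-yl)hex-5-en-1-yl]phenol F2 (both carbinol epimers). Oxidation with MnO2 should then give enone 19 as an isolated, metal-free compound. The route comes back at 19, which is closed to 20 with quinine as a separate operation.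

Step 14. The acyl azolium may only acylate O7 or O5 (ester formation without C–C bond formation). Facial control at the benzylic carbon may also be weakened because the nucleophile is itself chiral. Fallback: from 21, iminium catalysis ((E)-cinnamaldehyde, (S)-2-[diphenyl(trimethylsilyloxy)methyl]pyrrolidine, PhCO2H, CH2Cl2; Friedel–Crafts alkylation/hemiacetalisation of an activated phenol) should give the lactol (2R,3S,10S)-5,8-dihydroxy-2,3-dimethyl-6-[(2S)-5-methyl-2-(2-methylprop-1-en-1-yl)hex-5-en-1-yl]-10-phenyl-2,3,9,10-tetrahydro-4H,8H-pyrano[2,3-f]chromen-4-one F3 (both anomers). Oxidation with Ag2CO3 on Celite (toluene, 80 °C) should give lactone 23, where the route is rejoined; hydrolysis as in step 14 leads to 24.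

**Further compounds**
F1 | step 15 | (3S)-3-{(2R,3S,6R)-4-hydroxy-2,3-dimethyl-6-[(2S)-5-methyl-2-(2-methylprop-1-en-1-yl)hex-5-en-1-yl]-6-(3-methylbut-2-en-1-yl)-5,7-dioxo-3,5,6,7-tetrahydro-2H-chromen-8-yl}-3-phenylpropanoic acid | C=C(C)CC[C@H](C=C(C)C)C[C@]1(CC=C(C)C)C(=O)C2=C(O)[C@@H](C)[C@@H](C)OC2=C([C@@H](CC(=O)O)c2ccccc2)C1=O
F2 | step 12 | 2-[(2E)-1-hydroxy-2-methylbut-2-en-1-yl]-3,5-bis(methoxymethoxy)-4-[(2S)-5-methyl-2-(2-methylprop-1-en-1-yl)hex-5-en-1-yl]phenol | C=C(C)CC[C@H](C=C(C)C)Cc1c(OCOC)cc(O)c(C(O)/C(C)=C/C)c1OCOC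
F3 | step 14 | (2R,3S,10S)-5,8-dihydroxy-2,3-dimethyl-6-[(2S)-5-methyl-2-(2-methylprop-1-en-1-yl)hex-5-en-1-yl]-10-phenyl-2,3,9,10-tetrahydro-4H,8H-pyrano[2,3-f]chromen-4-one | C=C(C)CC[C@H](C=C(C)C)Cc1c(O)c2C(=O)[C@@H](C)[C@@H](C)Oc2c2[C@H](c3ccccc3)CC(O)Oc12
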